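**Retrosynthetic overview**
- The acid is unmasked last from its methyl ester, so that no free carboxylic acid is present while the acid-labile acetal is carried.
- The furan bears carbon only at C2 (C3, C4 and C5 are CH), so the C3=C4 bond is disconnected by ring-closing metathesis. The ring closes as a 2-alkyl-5-methoxy-2,5-dihydrofuran that aromatises by loss of methanol. Its precursor is the mixed acrolein acetal of a 1-alken-3-ol (carbinol carbon = furan C2, acetal carbon = furan C5).
- The C6–C7 bond comes from SN2 alkylation of dilithiated hex-5-ynoic acid with a C16 bromide that already carries the diene acetal; the carboxylate is methylated in the same flask.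
- The bromide comes from tetradecane-1,14-diol: monobromide, aldehyde, vinylmagnesium bromide addition, then palladium-catalysed addition of the alcohol to methoxyallene.
- The furan is the only ring and is formed in step 6.

Key step: step 6

Remark: the target is achiral; the carbinol and acetal centres that appear in 5, 7 and 10 to 12 are carried as racemic mixtures (both diastereomers where two centres are present), since both become sp2 carbons of the furan.

**Step 1**
Reactants: 1 tetradecane-1,14-diol
Product: 2 14-bromotetradecan-1-ol
Conditions: 48% aq. HBr (1.2 equiv), toluene, reflux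
Reagents that add atoms: hydrogen bromide, Br
Why: Acid-promoted SN2 monobromination of an α,ω-diol under two-phase toluene/aqueous HBr conditions, which are known to favour the bromo alcohol over the dibromide.

**Step 2**
Reactants: 2 14-bromotetradecan-1-ol
Product: 3 14-bromotetradecanal
Conditions: TEMPO (10 mol%), PhI(OAc)2 (1.1 equiv), CH2Cl2, rt
Reagents that add atoms: none
Why: Oxoammonium (TEMPO) oxidation of a primary alcohol should stop at the aldehyde in the absence of water and leaves the primary bromide untouched.

**Step 3**
Reactants: 3 14-bromotetradecanal; 4 vinylmagnesium bromide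
Product: 5 16-bromohexadec-1-en-3-ol (racemic)
Conditions: CH2=CHMgBr (1.2 equiv), THF, -78 to 0 °C; aq. NH4Cl
Reagents that add atoms: vinylmagnesium bromide, C=C[Mg]Br
Why: Grignard 1,2-addition to the aldehyde is fast at low temperature while the unactivated primary bromide does not react, and the new carbinol centre is formed racemic without control because it later becomes furan C2.

**Step 4**
Reactants: 5 16-bromohexadec-1-en-3-ol; 6 methoxyallene
Product: 7 16-bromo-3-(1-methoxyprop-2-enyloxy)hexadec-1-ene (racemic, both diastereomers)
Conditions: Pd(OAc)2 (5 mol%), dppp (7.5 mol%), Et3N (1.5 equiv), methoxyallene (3 equiv), MeCN, rt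
Reagents that add atoms: methoxyallene, COC=C=C
Why: Palladium-catalysed hydroalkoxylation of an alkoxyallene, in which zerovalent palladium formed in situ from Pd(OAc)2 and dppp gives a methoxy-substituted π-allyl complex that the alkoxide attacks at the oxygen-bearing terminus, should give the mixed acrolein acetal under basic conditions, the acetal centre being set without control and erased later.

**Step 5**
Reactants: 8 hex-5-ynoic acid; 7 16-bromo-3-(1-methoxyprop-2-enyloxy)hexadec-1-ene
Product: 11 methyl 20-(1-methoxyprop-2-enyloxy)docos-21-en-5-ynoate (racemic, both diastereomers), via dilithio hex-5-ynoate 9 (not isolated), via lithium carboxylate 10 (not isolated)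
Conditions: 8 (1.3 equiv), n-BuLi (2.5 equiv), THF/HMPA, -78 to 0 °C; then 7, 0 °C to rt; then MeI (5 equiv), rt; aq. NaHCO3 work-up
Reagents that add atoms: iodomethane, CI
Why: Alkylation of an alkynoic acid dianion, in which the acetylide carbon is the only strongly nucleophilic site and displaces the primary bromide by SN2 in THF/HMPA, followed by O-methylation of the HMPA-activated lithium carboxylate in the same flask, should give the ester without the base-stable acetal ever meeting acid.

**Step 6**
Reactants: 11 methyl 20-(1-methoxyprop-2-enyloxy)docos-21-en-5-ynoate
Product: 13 methyl 19-(furan-2-yl)nonadec-5-ynoate, via methoxydihydrofuran 12 (not isolated)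
Conditions: second-generation Grubbs catalyst (H2IMes)(PCy3)Cl2Ru=CHPh (3 mol%), CH2Cl2 (0.005 M), 40 °C, Ar sparge; then PPTS (20 mol%), rt
Reagents that add atoms: none
Why: The ruthenium benzylidene exchanges onto one of the two monosubstituted vinyl groups, the resulting alkylidene adds [2+2] to the other vinyl group, and cycloreversion of the ruthenacyclobutane releases ethene and forms the C3=C4 bond of methoxydihydrofuran 12. This is ring-closing olefin metathesis of a mixed acrolein acetal of an allylic alcohol, a known entry to 2-substituted furans once the cyclic acetal is ionised. The single ring closes as a five-membered 2,5-dihydrofuran from a 3-oxa-1,6-diene, with O1–C2 and O1–C5 already in place and only C3=C4 newly made. PPTS then protonates the ring methoxy group, methanol leaves to give a cyclic oxocarbenium ion, and loss of the proton at the alkyl-bearing C2 gives the aromatic furan, so no stereocentre is set and the two racemic centres of 11 are erased. The step needs chemoselectivity for diene closure over enyne metathesis at C5≡C6; the alkyne is internal, dialkyl-substituted and thirteen methylenes away, so reaching it within the molecule would require a large ring, while high dilution and sweeping out ethene with argon should suppress intermolecular enyne and ethene–alkyne cross metathesis.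

**Step 7**
Reactants: 13 methyl 19-(furan-2-yl)nonadec-5-ynoate
Product: 14 19-(furan-2-yl)nonadec-5-ynoic acid
Conditions: LiOH·H2O (3 equiv), THF/MeOH/H2O, rt; work-up with 1 M HCl to pH 4, 0 °C
Reagents that add atoms: lithium hydroxide, [Li+].[OH-]
Why: Saponification of the methyl ester by acyl–oxygen cleavage with hydroxide leaves the furan and the alkyne untouched, and brief cold acidification to pH 4 should liberate the acid without harming the 2-alkylfuran.

**Compound list**
1 | tetradecane-1,14-diol | OCCCCCCCCCCCCCCO | starting material
2 | 14-bromotetradecan-1-ol | OCCCCCCCCCCCCCCBr | intermediate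
3 | 14-bromotetradecanal | O=CCCCCCCCCCCCCCBr | intermediate
4 | vinylmagnesium bromide | C=C[Mg]Br | starting material
5 | 16-bromohexadec-1-en-3-ol (racemic) | C=CC(O)CCCCCCCCCCCCCBr | intermediate
6 | methoxyallene (1-methoxypropa-1,2-diene) | COC=C=C | starting material
7 | 16-bromo-3-(1-methoxyprop-2-enyloxy)hexadec-1-ene (racemic, both diastereomers) | C=CC(OC(OC)C=C)CCCCCCCCCCCCCBr | intermediate
8 | hex-5-ynoic acid | C#CCCCC(=O)O | starting material
9 | lithium 6-lithiohex-5-ynoate (dilithio hex-5-ynoate) | [Li]C#CCCCC(=O)O[Li] | intermediate
10 | lithium 20-(1-methoxyprop-2-enyloxy)docos-21-en-5-ynoate (racemic, both diastereomers) | [Li+].[O-]C(=O)CCCC#CCCCCCCCCCCCCCC(C=C)OC(OC)C=C | intermediate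
11 | methyl 20-(1-methoxyprop-2-enyloxy)docos-21-en-5-ynoate (racemic, both diastereomers) | COC(=O)CCCC#CCCCCCCCCCCCCCC(C=C)OC(OC)C=C | intermediate
12 | methyl 19-(5-methoxy-2,5-dihydrofuran-2-yl)nonadec-5-ynoate (racemic, cis and trans) | COC(=O)CCCC#CCCCCCCCCCCCCCC1C=CC(OC)O1 | intermediate
13 | methyl 19-(furan-2-yl)nonadec-5-ynoate | COC(=O)CCCC#CCCCCCCCCCCCCCc1ccco1 | intermediate
14 | 19-(furan-2-yl)nonadec-5-ynoic acid | OC(=O)CCCC#CCCCCCCCCCCCCCc1ccco1 | target

**Total step count:** 7
**Longest linear sequence:** 7 steps (1 → 2 → 3 → 5 → 7 → 11 → 13 → 14); hex-5-ynoic acid 8 enters at step 5 without prior steps.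

**Steps most likely to fail**

1. Step 6. The ruthenium alkylidene may be drawn into enyne metathesis at the C5≡C6 triple bond, either with liberated ethene or with a vinyl group of a second molecule. That would consume catalyst and divert material into dienes and oligomers before the five-membered ring closes. Fallback, from 7 back to 14: the furan would be closed before the alkyne is in the molecule. Bromo diene acetal 7 would be treated with second-generation Grubbs catalyst in CH2Cl2 at 40 °C to give 2-(13-bromotridecyl)-5-methoxy-2,5-dihydrofuran F1, which PPTS would aromatise in the same flask to 2-(13-bromotridecyl)furan F2. F2 would then alkylate dilithio species 9 (from 8 and n-BuLi in THF/HMPA), and work-up with cold dilute citric acid to pH 4 would give acid 14 directly, so that steps 5 and 7 fall away.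

2. Step 5. The sparingly soluble dilithio species may displace the long-chain bromide only slowly, with E2 elimination competing, and O-methylation of the lithium carboxylate may stay incomplete. Fallback, from 7 back to 11: the polarity of the C6–C7 construction would be changed so that a soluble monolithium acetylide is alkylated. Bromide 7 would react with LiC≡CH·H2NCH2CH2NH2 (lithium acetylide–ethylenediamine complex) in DMSO at rt to give 3-(1-methoxyprop-2-enyloxy)octadec-1-en-17-yne F3. Deprotonation with n-BuLi in THF at -78 °C would give its lithium acetylide, 18-lithio-3-(1-methoxyprop-2-enyloxy)octadec-1-en-17-yne F4. Alkylation of F4 with trimethyl 4-bromoorthobutyrate (4-bromo-1,1,1-trimethoxybutane) in THF/HMPA would give the ortho ester 22,22,22-trimethoxy-3-(1-methoxyprop-2-enyloxy)docos-1-en-17-yne F5. Brief hydrolysis in acetate buffer (pH 5)/THF at 0 °C, where a trimethyl ortho ester should be cleaved far faster than the acetal, would give methyl ester 11.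

3. Step 4. The hydroalkoxylation may stall through palladium-mediated oligomerisation of methoxyallene, and Et3N may slowly quaternise the primary bromide over a long reaction time. Fallback, from 5 back to 7: the acetal would be made by acid-catalysed acetal exchange instead of palladium catalysis. Alcohol 5 would be heated with a large excess of acrolein dimethyl acetal (3,3-dimethoxyprop-1-ene) and PPTS (5 mol%) in toluene over 5 Å molecular sieves to take up methanol, giving 7 directly (no new compound, F0).

**Further compounds**
F1 | step 6 | 2-(13-bromotridecyl)-5-methoxy-2,5-dihydrofuran | COC1C=CC(CCCCCCCCCCCCCBr)O1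
F2 | step 6 | 2-(13-bromotridecyl)furan | BrCCCCCCCCCCCCCc1ccco1
F3 | step 5 | 3-(1-methoxyprop-2-enyloxy)octadec-1-en-17-yne | C#CCCCCCCCCCCCCCC(C=C)OC(OC)C=C
F4 | step 5 | 18-lithio-3-(1-methoxyprop-2-enyloxy)octadec-1-en-17-yne | [Li]C#CCCCCCCCCCCCCCC(C=C)OC(OC)C=C
F5 | step 5 | 22,22,22-trimethoxy-3-(1-methoxyprop-2-enyloxy)docos-1-en-17-yne | COC(OC)(OC)CCCC#CCCCCCCCCCCCCCC(C=C)OC(OC)C=C
F0 | step 4 | none | none
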